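The tridepside is cut at its two aryl ester bonds into ring A (acid terminus), ring B (middle) and ring C (dihydroxy terminus), and the plan rests on building ring A from open chains. The feature exploited is the meta pair O2/O4 of ring A flanking the C3 methyl: O2 must become a methyl ether, O4 an aryl ester. One Wolff rearrangement/benzannulation cascade forms C5–C6, C2–C3, C4–C5 and C1–C2, closes ring A, and hands over O2 as free phenol and O4 as silyl ether, with the C1 ester and both methyls placed. Its precursor is a benzyl (E)-3-methylpent-2-enoate carrying a terminal diazo ketone, partnered with a siloxypropyne.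

Key step: step 4

**Atom labels**
- Ring A: C1 (CO2H), C2 (OMe), C3 (Me), C4 (O-acyl), C5 (H), C6 (Me).
- Ring B: C1′ (C=O), C2′ (OMe), C3′ (Me), C4′ (O-acyl), C5′ (Me), C6′ (Me).
- Ring C: C1″ (C=O), C2″ (OH), C3″ (Me), C4″ (OH), C5″ (H), C6″ (Me).

**Assumption:** the target is achiral, so no stereocentre has to be set. The only stereochemical element in the route is the E geometry of the enoate, which is carried up to the ring closure.

**Design notes**
- The diazo ketone is made from the methyl ketone by diazo transfer. The acid chloride/diazomethane route is avoided because the alkene lies between two carbonyl groups, is a strong dipolarophile, and would take up diazomethane as a pyrazoline.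
- The cascade is run with light above 300 nm and excess alkyne, to protect the alkene geometry.
- Rings B and C both come from one aldehyde.
- In ring B the formyl group serves as a masked carboxyl, and its hydrogen bond to O2′–H replaces a protecting group.
- All benzyl groups leave together in the last step.

**Step 1**
Reactants: 1 butane-2,3-dione; 2 benzyl (triphenylphosphoranylidene)acetate
Product: 3 benzyl (2E)-3-methyl-4-oxopent-2-enoate
Conditions: 1 (3 equiv), CH2Cl2, 0 °C to rt
Reagents that add atoms: none
Why: Wittig olefination of an activated 1,2-diketone carbonyl by a stabilised ylide should stop at one carbonyl when the volatile diketone is in excess, and should place the ester trans to the acetyl group, as is usual for ester ylides.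

**Step 2**
Reactants: 3 benzyl (2E)-3-methyl-4-oxopent-2-enoate
Product: 5 benzyl (2E)-5-diazo-3-methyl-4-oxopent-2-enoate, via trifluoroacetyl diketone 4 (not isolated)
Conditions: LiN(SiMe3)2, THF, −78 °C; CF3CO2CH2CF3; aq HCl; then MsN3, Et3N, H2O, MeCN, rt
Reagents that add atoms: methanesulfonyl azide, CS(=O)(=O)N=[N+]=[N-] (both diazo nitrogens); 2,2,2-trifluoroethyl trifluoroacetate, O=C(OCC(F)(F)F)C(F)(F)F (CF3CO group, held only by 4)
Why: Detrifluoroacetylative Regitz-type diazo transfer, in which kinetic deprotonation at the acetyl CH3, Claisen trifluoroacetylation, azide attack and loss of the CF3CO group install the diazo group on an enone without any 1,3-dipole reagent meeting the electron-poor alkene.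

**Step 3**
Reactants: 6 propyne; 7 triisopropylsilyl trifluoromethanesulfonate
Product: 10 1-(triisopropylsilyloxy)prop-1-yne, via lithium propynide 8 (not isolated), via lithium propynolate 9 (not isolated)
Conditions: n-BuLi, THF, −78 °C; t-BuOOLi (from t-BuOOH, LiN(SiMe3)2), −78 to 0 °C; 7, −78 to 0 °C
Reagents that add atoms: tert-butyl hydroperoxide, CC(C)(C)OO (the oxygen); n-butyllithium, [Li]CCCC (lithium, held only by 8 and 9)
Why: Electrophilic oxygenation of a lithium acetylide by lithium tert-butyl peroxide gives the ynolate, which the bulky hard silyl triflate should capture on oxygen (ynolate O-silylation) rather than on carbon.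

**Step 4**
Reactants: 5 benzyl (2E)-5-diazo-3-methyl-4-oxopent-2-enoate; 10 1-(triisopropylsilyloxy)prop-1-yne
Product: 15 benzyl 2-hydroxy-3,6-dimethyl-4-(triisopropylsilyloxy)benzoate, via vinylketene 11 (not isolated), via vinylcyclobutenone 12 (not isolated), via dienylketene 13 (not isolated), via cyclohexadienone tautomer 14 (not isolated)
Conditions: 10 (2 equiv), degassed ClCH2CH2Cl, hν (medium-pressure Hg lamp, Pyrex, above 300 nm), rt; then 80 °C
Reagents that add atoms: none
Why: Light expels N2 from 5 and the alkenyl carbon C6 shifts to the diazo carbon C5 (Wolff rearrangement), giving vinylketene 11 whose carbonyl carbon is the future C2. The siloxyalkyne adds across the ketene C=C in a [2+2] step (C2–C3 and C4–C5) to give 12, whose four-electron conrotatory opening breaks the temporary C2–C5 bond and gives dienylketene 13. Ring A then closes by a six-electron disrotatory electrocyclisation joining the ketene carbon C2 to the ester-bearing C1, with H as the inward group at C1 because the alkene is E, and enolisation of 14 gives the phenol. This is the Danheiser benzannulation in its photochemical diazo ketone form, a reaction type known for alpha-diazo enones with siloxyalkynes. No lasting stereocentre is formed, and the selectivity needed is regiochemical: the methyl-bearing alkyne carbon is the nucleophilic end of the ynol ether and attacks the electrophilic ketene carbonyl, so the methyl lands on C3, the silyl group stays on O4 and the former ketene oxygen appears as free O2–H. The E alkene keeps the ester carbonyl away from the ketene so that oxa-electrocyclisation to a pyranone cannot compete, and long-wavelength light plus excess alkyne protect that geometry.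

**Step 5**
Reactants: 15 benzyl 2-hydroxy-3,6-dimethyl-4-(triisopropylsilyloxy)benzoate
Product: 16 benzyl 2-methoxy-3,6-dimethyl-4-(triisopropylsilyloxy)benzoate
Conditions: MeI, K2CO3, acetone, reflux
Reagents that add atoms: iodomethane, CI
Why: Williamson O-methylation of the only free phenol, in which the bulky aryl silyl ether next to the C3 methyl should survive carbonate in an aprotic solvent so that O4 stays masked.

**Step 6**
Reactants: 16 benzyl 2-methoxy-3,6-dimethyl-4-(triisopropylsilyloxy)benzoate
Product: 17 benzyl 4-hydroxy-2-methoxy-3,6-dimethylbenzoate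
Conditions: Bu4NF, AcOH, THF, 0 °C
Reagents that add atoms: none
Why: Fluoride-induced desilylation of an aryl silyl ether, buffered with acetic acid so that the phenoxide is protonated at once and the benzyl ester is left alone.

**Step 7**
Reactants: 18 2,5-dimethylresorcinol
Product: 20 2,4-dihydroxy-3,6-dimethylbenzaldehyde, via aryl iminium chloride 19 (not isolated)
Conditions: POCl3, DMF, MeCN, 0 °C to rt; then H2O, 50 °C
Reagents that add atoms: N,N-dimethylformamide, CN(C)C=O (formyl carbon); water, O (formyl oxygen); phosphoryl chloride, O=P(Cl)(Cl)Cl (chloride, held only by 19)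
Why: Vilsmeier–Haack formylation at one of the two equivalent ring positions that are ortho to one hydroxyl and para to the other, after which the iminium group deactivates the ring against a second attack.

**Step 8**
Reactants: 20 2,4-dihydroxy-3,6-dimethylbenzaldehyde
Product: 21 2,4-bis(benzyloxy)-3,6-dimethylbenzaldehyde
Conditions: BnBr (2.5 equiv), K2CO3, DMF, 60 °C
Reagents that add atoms: benzyl bromide, BrCc1ccccc1
Why: Double Williamson etherification, run warm with excess bromide so that the hydrogen-bonded O2″ hydroxyl is alkylated as well as O4″.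

**Step 9**
Reactants: 21 2,4-bis(benzyloxy)-3,6-dimethylbenzaldehyde
Product: 22 2,4-bis(benzyloxy)-3,6-dimethylbenzoic acid
Conditions: NaClO2, NaH2PO4, 2-methylbut-2-ene, t-BuOH/THF/H2O, rt
Reagents that add atoms: sodium chlorite, [Na+].[O-]Cl=O
Why: Pinnick oxidation turns the hindered aldehyde into the acid near neutral pH, and the alkene scavenger removes HOCl before it can chlorinate the free C5″ position.

**Step 10**
Reactants: 20 2,4-dihydroxy-3,6-dimethylbenzaldehyde
Product: 23 2,4,5-trimethylbenzene-1,3-diol
Conditions: Et3SiH (3 equiv), CF3CO2H, CH2Cl2, 0 °C to rt (aldehyde added slowly)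
Reagents that add atoms: none
Why: Ionic hydrogenation, in which hydride transfer to the protonated aldehyde and then to the benzylic cation stabilised by both hydroxyls converts CHO into CH3, with excess silane intercepting the cation before it can attack the product arene.

**Step 11**
Reactants: 23 2,4,5-trimethylbenzene-1,3-diol
Product: 25 2,4-dihydroxy-3,5,6-trimethylbenzaldehyde, via aryl iminium chloride 24 (not isolated)
Conditions: POCl3, DMF, MeCN, 0 °C to rt; then H2O, 50 °C
Reagents that add atoms: N,N-dimethylformamide, CN(C)C=O (formyl carbon); water, O (formyl oxygen); phosphoryl chloride, O=P(Cl)(Cl)Cl (chloride, held only by 24)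
Why: Vilsmeier–Haack formylation at the only unsubstituted ring carbon, which is ortho to one hydroxyl and para to the other.

**Step 12**
Reactants: 22 2,4-bis(benzyloxy)-3,6-dimethylbenzoic acid; 25 2,4-dihydroxy-3,5,6-trimethylbenzaldehyde
Product: 27 4-formyl-3-hydroxy-2,5,6-trimethylphenyl 2,4-bis(benzyloxy)-3,6-dimethylbenzoate, via mixed trifluoroacetic anhydride 26 (not isolated)
Conditions: (CF3CO)2O, toluene, 0 °C to rt; aq NaHCO3 work-up
Reagents that add atoms: trifluoroacetic anhydride, O=C(OC(=O)C(F)(F)F)C(F)(F)F (CF3CO group, held only by 26)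
Why: Esterification through the mixed trifluoroacetic anhydride, which for a 2,6-disubstituted electron-rich benzoic acid ionises to a slim linear acylium ion able to reach the doubly flanked O4′, while O2′–H is tied up in its hydrogen bond to the formyl group.

**Step 13**
Reactants: 27 4-formyl-3-hydroxy-2,5,6-trimethylphenyl 2,4-bis(benzyloxy)-3,6-dimethylbenzoate
Product: 28 4-formyl-3-methoxy-2,5,6-trimethylphenyl 2,4-bis(benzyloxy)-3,6-dimethylbenzoate
Conditions: MeI, K2CO3, DMF, rt
Reagents that add atoms: iodomethane, CI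
Why: Williamson O-methylation of the remaining chelated phenol, in which the depside ester is shielded by four ortho substituents and cannot migrate to the meta oxygen, so carbonate in DMF should leave it intact.

**Step 14**
Reactants: 28 4-formyl-3-methoxy-2,5,6-trimethylphenyl 2,4-bis(benzyloxy)-3,6-dimethylbenzoate
Product: 29 4-{[2,4-bis(benzyloxy)-3,6-dimethylbenzoyl]oxy}-2-methoxy-3,5,6-trimethylbenzoic acid
Conditions: NaClO2, NaH2PO4, 2-methylbut-2-ene (large excess), t-BuOH/THF/H2O, rt
Reagents that add atoms: sodium chlorite, [Na+].[O-]Cl=O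
Why: Pinnick oxidation unmasks the ring B carboxyl under buffered conditions that touch neither the aryl ester nor the benzyl ethers.

**Step 15**
Reactants: 29 4-{[2,4-bis(benzyloxy)-3,6-dimethylbenzoyl]oxy}-2-methoxy-3,5,6-trimethylbenzoic acid; 17 benzyl 4-hydroxy-2-methoxy-3,6-dimethylbenzoate
Product: 31 benzyl 4-[(4-{[2,4-bis(benzyloxy)-3,6-dimethylbenzoyl]oxy}-2-methoxy-3,5,6-trimethylbenzoyl)oxy]-2-methoxy-3,6-dimethylbenzoate, via mixed trifluoroacetic anhydride 30 (not isolated)
Conditions: (CF3CO)2O, toluene, 0 °C to rt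
Reagents that add atoms: trifluoroacetic anhydride, O=C(OC(=O)C(F)(F)F)C(F)(F)F (CF3CO group, held only by 30)
Why: The same mixed-anhydride esterification, easier here because O4 of 17 is the only nucleophile present and has just one ortho methyl, and because benzyl ester and benzyl ethers tolerate trifluoroacetic acid at room temperature.

**Step 16**
Reactants: 31 benzyl 4-[(4-{[2,4-bis(benzyloxy)-3,6-dimethylbenzoyl]oxy}-2-methoxy-3,5,6-trimethylbenzoyl)oxy]-2-methoxy-3,6-dimethylbenzoate
Product: 32 4-[(4-{[2,4-dihydroxy-3,6-dimethylbenzoyl]oxy}-2-methoxy-3,5,6-trimethylbenzoyl)oxy]-2-methoxy-3,6-dimethylbenzoic acid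
Conditions: H2 (1 atm), 10% Pd/C, EtOAc, rt
Reagents that add atoms: none
Why: Catalytic hydrogenolysis removes the benzyl ester and both benzyl ethers in one operation, while aryl esters, methyl ethers and the arenes are inert under these conditions.

**Compound list**

1 | butane-2,3-dione | CC(=O)C(C)=O | starting material
2 | benzyl (triphenylphosphoranylidene)acetate | O=C(C=P(c1ccccc1)(c1ccccc1)c1ccccc1)OCc1ccccc1 | starting material
3 | benzyl (2E)-3-methyl-4-oxopent-2-enoate | CC(=O)/C(C)=C/C(=O)OCc1ccccc1 | intermediate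
4 | benzyl (2E)-7,7,7-trifluoro-3-methyl-4,6-dioxohept-2-enoate | O=C(OCc1ccccc1)/C=C(\C)C(=O)CC(=O)C(F)(F)F | intermediate
5 | benzyl (2E)-5-diazo-3-methyl-4-oxopent-2-enoate | O=C(OCc1ccccc1)/C=C(\C)C(=O)C=[N+]=[N-] | intermediate
6 | propyne | CC#C | starting material
7 | triisopropylsilyl trifluoromethanesulfonate | CC(C)[Si](OS(=O)(=O)C(F)(F)F)(C(C)C)C(C)C | starting material
8 | lithium prop-1-yn-1-ide | CC#[C-].[Li+] | intermediate
9 | lithium prop-1-yn-1-olate | CC#C[O-].[Li+] | intermediate
10 | 1-(triisopropylsilyloxy)prop-1-yne | CC#CO[Si](C(C)C)(C(C)C)C(C)C | intermediate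
11 | benzyl (2E)-3-methyl-5-oxopenta-2,4-dienoate | O=C(OCc1ccccc1)/C=C(\C)C=C=O | intermediate
12 | benzyl (2E)-3-[3-methyl-4-oxo-2-(triisopropylsilyloxy)cyclobut-2-en-1-yl]but-2-enoate (racemic) | O=C(OCc1ccccc1)/C=C(\C)C1C(=O)C(C)=C1O[Si](C(C)C)(C(C)C)C(C)C | intermediate
13 | benzyl (2E,4E)-3,6-dimethyl-7-oxo-5-(triisopropylsilyloxy)hepta-2,4,6-trienoate | O=C(OCc1ccccc1)/C=C(\C)/C=C(/O[Si](C(C)C)(C(C)C)C(C)C)C(C)=C=O | intermediate
14 | benzyl 2,5-dimethyl-6-oxo-4-(triisopropylsilyloxy)cyclohexa-2,4-diene-1-carboxylate (racemic) | O=C(OCc1ccccc1)C1C(C)=CC(O[Si](C(C)C)(C(C)C)C(C)C)=C(C)C1=O | intermediate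
15 | benzyl 2-hydroxy-3,6-dimethyl-4-(triisopropylsilyloxy)benzoate | Cc1cc(O[Si](C(C)C)(C(C)C)C(C)C)c(C)c(O)c1C(=O)OCc1ccccc1 | intermediate
16 | benzyl 2-methoxy-3,6-dimethyl-4-(triisopropylsilyloxy)benzoate | COc1c(C)c(O[Si](C(C)C)(C(C)C)C(C)C)cc(C)c1C(=O)OCc1ccccc1 | intermediate
17 | benzyl 4-hydroxy-2-methoxy-3,6-dimethylbenzoate | COc1c(C)c(O)cc(C)c1C(=O)OCc1ccccc1 | intermediate
18 | 2,5-dimethylresorcinol | Cc1cc(O)c(C)c(O)c1 | starting material
19 | N-[(2,4-dihydroxy-3,6-dimethylphenyl)methylidene]-N-methylmethanaminium chloride | C[N+](C)=Cc1c(C)cc(O)c(C)c1O.[Cl-] | intermediate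
20 | 2,4-dihydroxy-3,6-dimethylbenzaldehyde | O=Cc1c(C)cc(O)c(C)c1O | intermediate
21 | 2,4-bis(benzyloxy)-3,6-dimethylbenzaldehyde | O=Cc1c(C)cc(OCc2ccccc2)c(C)c1OCc1ccccc1 | intermediate
22 | 2,4-bis(benzyloxy)-3,6-dimethylbenzoic acid | O=C(O)c1c(C)cc(OCc2ccccc2)c(C)c1OCc1ccccc1 | intermediate
23 | 2,4,5-trimethylbenzene-1,3-diol | Cc1cc(O)c(C)c(O)c1C | intermediate
24 | N-[(2,4-dihydroxy-3,5,6-trimethylphenyl)methylidene]-N-methylmethanaminium chloride | C[N+](C)=Cc1c(C)c(C)c(O)c(C)c1O.[Cl-] | intermediate
25 | 2,4-dihydroxy-3,5,6-trimethylbenzaldehyde | O=Cc1c(C)c(C)c(O)c(C)c1O | intermediate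
26 | 2,4-bis(benzyloxy)-3,6-dimethylbenzoic trifluoroacetic anhydride | O=C(OC(=O)C(F)(F)F)c1c(C)cc(OCc2ccccc2)c(C)c1OCc1ccccc1 | intermediate
27 | 4-formyl-3-hydroxy-2,5,6-trimethylphenyl 2,4-bis(benzyloxy)-3,6-dimethylbenzoate | O=Cc1c(C)c(C)c(OC(=O)c2c(C)cc(OCc3ccccc3)c(C)c2OCc2ccccc2)c(C)c1O | intermediate
28 | 4-formyl-3-methoxy-2,5,6-trimethylphenyl 2,4-bis(benzyloxy)-3,6-dimethylbenzoate | O=Cc1c(C)c(C)c(OC(=O)c2c(C)cc(OCc3ccccc3)c(C)c2OCc2ccccc2)c(C)c1OC | intermediate
29 | 4-{[2,4-bis(benzyloxy)-3,6-dimethylbenzoyl]oxy}-2-methoxy-3,5,6-trimethylbenzoic acid | O=C(O)c1c(C)c(C)c(OC(=O)c2c(C)cc(OCc3ccccc3)c(C)c2OCc2ccccc2)c(C)c1OC | intermediate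
30 | 4-{[2,4-bis(benzyloxy)-3,6-dimethylbenzoyl]oxy}-2-methoxy-3,5,6-trimethylbenzoic trifluoroacetic anhydride | O=C(OC(=O)C(F)(F)F)c1c(C)c(C)c(OC(=O)c2c(C)cc(OCc3ccccc3)c(C)c2OCc2ccccc2)c(C)c1OC | intermediate
31 | benzyl 4-[(4-{[2,4-bis(benzyloxy)-3,6-dimethylbenzoyl]oxy}-2-methoxy-3,5,6-trimethylbenzoyl)oxy]-2-methoxy-3,6-dimethylbenzoate | COc1c(C)c(OC(=O)c2c(C)c(C)c(OC(=O)c3c(C)cc(OCc4ccccc4)c(C)c3OCc3ccccc3)c(C)c2OC)cc(C)c1C(=O)OCc1ccccc1 | intermediate
32 | 4-[(4-{[2,4-dihydroxy-3,6-dimethylbenzoyl]oxy}-2-methoxy-3,5,6-trimethylbenzoyl)oxy]-2-methoxy-3,6-dimethylbenzoic acid (CNP0425440.0) | COc1c(C)c(OC(=O)c2c(C)c(C)c(OC(=O)c3c(C)cc(O)c(C)c3O)c(C)c2OC)cc(C)c1C(=O)O | target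

**Total step count:** 16.
**Longest linear sequence:** 8 steps (7, 10, 11, 12, 13, 14, 15, 16). The arm through the key step counts 7 (1, 2, 4, 5, 6, 15, 16).

**Steps most likely to fail**

1. **Step 4.** Four processes could drain the cascade:
   - light-induced E to Z isomerisation of the enoate, followed by closure of the ketene onto the ester carbonyl;
   - collapse of the first zwitterionic adduct at the ester-stabilised chain end instead of at the ketene alpha carbon, which would exchange the roles of O2 and O4;
   - capture of the ketene by the phenol already formed;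
   - ketene dimerisation.

   The fallback gives up ring construction and differentiates the oxygens on an existing arene. It sets out from 20 and comes back at 16. Silylation with i-Pr3SiCl and imidazole in CH2Cl2 should take place only at O4, since O2–H is chelated to the formyl group, and gives 2-hydroxy-3,6-dimethyl-4-(triisopropylsilyloxy)benzaldehyde F1. MeI and K2CO3 in acetone give 2-methoxy-3,6-dimethyl-4-(triisopropylsilyloxy)benzaldehyde F2. Pinnick oxidation gives 2-methoxy-3,6-dimethyl-4-(triisopropylsilyloxy)benzoic acid F3. Carboxylate alkylation with BnBr and KHCO3 in DMF then gives 16.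

2. **Step 2.** The lithium amide may also deprotonate the C3 methyl, which is vinylogous to the ester. The enolate may in addition add in Michael fashion to the very electrophilic enone ester. The fallback uses neither strong base nor diazo transfer. It sets out from 3 and comes back at 5. Soft enolisation with Me3SiOTf and Et3N in CH2Cl2 at 0 °C gives benzyl (2E)-3-methyl-4-(trimethylsilyloxy)penta-2,4-dienoate F4. N-Bromosuccinimide in THF at −78 °C gives benzyl (2E)-5-bromo-3-methyl-4-oxopent-2-enoate F5. N,N′-Ditosylhydrazine and DBU in THF at 0 °C displace the bromide and then eliminate two sulfinate groups to give 5.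

3. **Step 12.** Acylation at O4′, which sits between two methyl groups, may be slow enough for leakage to O2′ or for loss of a benzyl ether in the acidic medium. The fallback removes the competing oxygen first and couples under basic conditions. It sets out from 25 and 22 and comes back at 28.
   - Allyl bromide and K2CO3 in acetone alkylate the more acidic, unchelated O4′ to give 4-(allyloxy)-2-hydroxy-3,5,6-trimethylbenzaldehyde F6.
   - MeI and K2CO3 in DMF give 4-(allyloxy)-2-methoxy-3,5,6-trimethylbenzaldehyde F7.
   - Tsuji–Trost deallylation with Pd(PPh3)4 (zerovalent palladium) and morpholine in THF gives 4-hydroxy-2-methoxy-3,5,6-trimethylbenzaldehyde F8.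
   - Acid 22 is converted with (COCl)2 and catalytic DMF into 2,4-bis(benzyloxy)-3,6-dimethylbenzoyl chloride F9.
   - NaH in THF turns F8 into sodium 4-formyl-3-methoxy-2,5,6-trimethylphenolate F10, which is acylated by F9 to give 28.

**Further compounds**

F1 | step 4 | 2-hydroxy-3,6-dimethyl-4-(triisopropylsilyloxy)benzaldehyde | O=Cc1c(C)cc(O[Si](C(C)C)(C(C)C)C(C)C)c(C)c1O
F2 | step 4 | 2-methoxy-3,6-dimethyl-4-(triisopropylsilyloxy)benzaldehyde | O=Cc1c(C)cc(O[Si](C(C)C)(C(C)C)C(C)C)c(C)c1OC
F3 | step 4 | 2-methoxy-3,6-dimethyl-4-(triisopropylsilyloxy)benzoic acid | O=C(O)c1c(C)cc(O[Si](C(C)C)(C(C)C)C(C)C)c(C)c1OC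
F4 | step 2 | benzyl (2E)-3-methyl-4-(trimethylsilyloxy)penta-2,4-dienoate | C=C(O[Si](C)(C)C)/C(C)=C/C(=O)OCc1ccccc1
F5 | step 2 | benzyl (2E)-5-bromo-3-methyl-4-oxopent-2-enoate | O=C(CBr)/C(C)=C/C(=O)OCc1ccccc1
F6 | step 12 | 4-(allyloxy)-2-hydroxy-3,5,6-trimethylbenzaldehyde | O=Cc1c(C)c(C)c(OCC=C)c(C)c1O
F7 | step 12 | 4-(allyloxy)-2-methoxy-3,5,6-trimethylbenzaldehyde | O=Cc1c(C)c(C)c(OCC=C)c(C)c1OC
F8 | step 12 | 4-hydroxy-2-methoxy-3,5,6-trimethylbenzaldehyde | O=Cc1c(C)c(C)c(O)c(C)c1OC
F9 | step 12 | 2,4-bis(benzyloxy)-3,6-dimethylbenzoyl chloride | O=C(Cl)c1c(C)cc(OCc2ccccc2)c(C)c1OCc1ccccc1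
F10 | step 12 | sodium 4-formyl-3-methoxy-2,5,6-trimethylphenolate | O=Cc1c(C)c(C)c([O-])c(C)c1OC.[Na+]
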